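**Plan** (halimane numbering: ring A = C1–C5, C10 with the C1=C10 alkene; ring B = C5–C10; C9 bears methyl C20 and the side chain C11–C15; C8 bears methyl C17)
- Cuts: the C15–O ester bond; then C5–C10 and C6–C7 together; then C1–C2 (enolate alkylation), C8–C9 (Ireland–Claisen) and C9–C20 (carboalumination).
- Enabling feature: the C5–C6 ethano unit of ring B lies between the vinylic C10 of the ring A alkene and the methylene C7, which the C9–C8 backbone holds 1,4. A C10 alkenyl electrophile and a C7 alkyl electrophile can therefore be added across a pendant C5=C6 vinyl group, closing ring A and ring B at once.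
- Forward: (R)-citronellol → alkyne → (E)-allylic propanoate → Claisen acid (C8, C9) → methyl ketone → chain extension (C1–C6) → (Z)-enol triflate/bromide → reductive bicyclisation (ring A, then ring B) → 2-glyceryl ester.
- Stereochemistry: C13 comes from (R)-citronellol; C8 and C9 from the chair Ireland–Claisen ((E)-alkene, E(O)-boron enolate, face chosen by the chiral borane); C5 from the key step (chiral ligand on nickel).

Key step: step 16

Assumption: the (R,R) antipode written for the chiral bromoborane (step 6) is taken as the one that gives the (8R,9R) pair; the mirror-image reagent would be used if the sense proved opposite. The enantiomer of the bioxazoline ligand (step 16) is chosen to deliver the 5S centre.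

**Step 1**
Reactants: 1 (R)-citronellol
Product: 2 tert-butyl{[(3R)-3,7-dimethyloct-6-en-1-yl]oxy}diphenylsilane
Conditions: TBDPSCl, imidazole, DMF, 0 °C to rt
Reagents that add atoms: tert-butyl(chloro)diphenylsilane, CC(C)(C)[Si](Cl)(c1ccccc1)c1ccccc1
Why: O-Silylation masks the primary alcohol that later becomes the C15 carboxyl, and the C13 stereocentre is taken unchanged from the chiral pool.

**Step 2**
Reactants: 2
Product: 4 (4R)-6-[(tert-butyldiphenylsilyl)oxy]-4-methylhexanal, via ozonide 3 (not isolated)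
Conditions: O3, CH2Cl2, −78 °C; then Me2S, −78 °C to rt
Reagents that add atoms: ozone, [O-][O+]=O
Why: Ozonolysis with reductive work-up cleaves the only alkene to the aldehyde whose carbonyl carbon becomes C9.

**Step 3**
Reactants: 4
Product: 5 tert-butyl{[(3R)-3-methylhept-6-yn-1-yl]oxy}diphenylsilane
Conditions: dimethyl (1-diazo-2-oxopropyl)phosphonate, K2CO3, MeOH, 0 °C to rt
Reagents that add atoms: dimethyl (1-diazo-2-oxopropyl)phosphonate, COP(=O)(OC)C(=[N+]=[N-])C(C)=O
Why: Seyferth–Gilbert homologation with the Ohira–Bestmann reagent should convert the enolisable aldehyde into the terminal alkyne under mild carbonate conditions, adding C10.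

**Step 4**
Reactants: 5
Product: 7 (2E,6R)-8-[(tert-butyldiphenylsilyl)oxy]-3,6-dimethyloct-2-en-1-ol, via alkenylalane 6 (not isolated)
Conditions: AlMe3, Zr(C5H5)2Cl2 (cat.), CH2Cl2, 0 °C to rt; then n-BuLi, THF, −78 °C; (CH2O)n, −78 °C to rt
Reagents that add atoms: trimethylaluminium, C[Al](C)C; formaldehyde (as paraformaldehyde), C=O
Why: Negishi zirconium-catalysed carboalumination adds methyl (C20) and aluminium syn and regioselectively across the terminal alkyne, so the (E)-trisubstituted alkene is fixed before the alanate is hydroxymethylated.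

**Step 5**
Reactants: 7; 8 propanoyl chloride
Product: 9 (2E,6R)-8-[(tert-butyldiphenylsilyl)oxy]-3,6-dimethyloct-2-en-1-yl propanoate
Conditions: pyridine, DMAP (cat.), CH2Cl2, 0 °C
Reagents that add atoms: none
Why: Acylation of the primary allylic alcohol installs the propanoate whose three carbons become C7, C8 and C17.

**Step 6**
Reactants: 9
Product: 11 (2S,3S,6R)-8-[(tert-butyldiphenylsilyl)oxy]-3-ethenyl-2,3,6-trimethyloctanoic acid, via boron ketene acetal 10 (not isolated)
Conditions: (4R,5R)-2-bromo-4,5-diphenyl-1,3-bis{[3,5-bis(trifluoromethyl)phenyl]sulfonyl}-1,3,2-diazaborolidine, Et3N, toluene/hexane, −78 °C, then −20 °C to rt; aqueous work-up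
Reagents that add atoms: none
Why: Enantioselective Ireland–Claisen rearrangement through a chiral boron enolate, in which the E(O)-enolate (methyl cis to the allylic oxygen) and the (E)-alkene react through a chair with both methyls axial, so C8 and the quaternary C9 form with the methyls syn along C7–C10 while the C2-symmetric diazaborolidine selects the enantiotopic chair.

**Step 7**
Reactants: 11
Product: 12 (2S,3S,6R)-8-[(tert-butyldiphenylsilyl)oxy]-3-ethenyl-2,3,6-trimethyloctan-1-ol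
Conditions: LiAlH4, THF, 0 °C to rt
Reagents that add atoms: none
Why: Hydride reduction of the carboxylic acid should give the primary alcohol at C7 without touching the vinyl group or the silyl ether.

**Step 8**
Reactants: 12
Product: 13 tert-butyl{[(2S,3S,6R)-8-[(tert-butyldiphenylsilyl)oxy]-3-ethenyl-2,3,6-trimethyloctyl]oxy}dimethylsilane
Conditions: TBSCl, imidazole, DMF, rt
Reagents that add atoms: tert-butyl(chloro)dimethylsilane, CC(C)(C)[Si](C)(C)Cl
Why: Silylation with the smaller TBS group differentiates the C7 oxygen from the TBDPS-protected C15 oxygen for later selective release.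

**Step 9**
Reactants: 13
Product: 14 (3R,6R)-8-[(tert-butyldiphenylsilyl)oxy]-3-{(2S)-1-[(tert-butyldimethylsilyl)oxy]propan-2-yl}-3,6-dimethyloctan-2-one
Conditions: PdCl2 (10 mol %), CuCl, O2 (1 atm), DMF/H2O (7:1), rt
Reagents that add atoms: water, O
Why: Tsuji–Wacker oxidation should convert the monosubstituted vinyl group with Markovnikov selectivity into the methyl ketone, making C10 a carbonyl carbon that can enolise only towards C1.

**Step 10**
Reactants: 15 methyl 3,3-dimethylpent-4-enoate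
Product: 16 3,3-dimethylpent-4-en-1-ol
Conditions: LiAlH4, Et2O, 0 °C
Reagents that add atoms: none
Why: Hydride reduction of the ester gives the primary alcohol of the C2–C6 fragment that carries the gem-dimethyl carbon C4 and the C5=C6 vinyl group.

**Step 11**
Reactants: 16
Product: 17 5-iodo-3,3-dimethylpent-1-ene
Conditions: I2, PPh3, imidazole, CH2Cl2, 0 °C
Reagents that add atoms: iodine, II
Why: Appel-type iodination turns the primary alcohol into the iodide needed for the enolate alkylation.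

**Step 12**
Reactants: 14; 17
Product: 19 (3R,6R)-1-[(tert-butyldiphenylsilyl)oxy]-6-{(2S)-1-[(tert-butyldimethylsilyl)oxy]propan-2-yl}-3,6,11,11-tetramethyltridec-12-en-7-one, via lithium enolate 18 (not isolated)
Conditions: LiN(iPr)2, THF, −78 °C; then 17, DMPU, −78 to −20 °C
Reagents that add atoms: none
Why: Alkylation of the kinetic lithium enolate, which can form only on the methyl side because C9 is quaternary, joins C1 to C2 and completes the carbon chain of ring A.

**Step 13**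
Reactants: 19
Product: 21 (3R,6R,7Z)-1-[(tert-butyldiphenylsilyl)oxy]-6-{(2S)-1-[(tert-butyldimethylsilyl)oxy]propan-2-yl}-3,6,11,11-tetramethyltrideca-7,12-dien-7-yl trifluoromethanesulfonate, via potassium enolate 20 (not isolated)
Conditions: KN(SiMe3)2, THF, −78 °C; PhNTf2, −78 to 0 °C
Reagents that add atoms: N-phenylbis(trifluoromethanesulfonimide), O=S(=O)(N(c1ccccc1)S(=O)(=O)C(F)(F)F)C(F)(F)F
Why: Deprotonation of a ketone flanked by a quaternary carbon should give only the Z(O)-enolate, and O-triflation traps it as the (Z)-enol triflate with the leaving group cis to the C2–C6 tether.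

**Step 14**
Reactants: 21
Product: 22 (3R,6R,7Z)-1-[(tert-butyldiphenylsilyl)oxy]-6-[(2S)-1-hydroxypropan-2-yl]-3,6,11,11-tetramethyltrideca-7,12-dien-7-yl trifluoromethanesulfonate
Conditions: HF·pyridine, pyridine, THF, 0 °C
Reagents that add atoms: none
Why: Buffered HF should cleave the primary TBS ether selectively in the presence of the bulkier TBDPS ether and the enol triflate.

**Step 15**
Reactants: 22
Product: 23 (3R,6R,7Z)-6-[(2S)-1-bromopropan-2-yl]-1-[(tert-butyldiphenylsilyl)oxy]-3,6,11,11-tetramethyltrideca-7,12-dien-7-yl trifluoromethanesulfonate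
Conditions: CBr4, PPh3, CH2Cl2, 0 °C
Reagents that add atoms: carbon tetrabromide, BrC(Br)(Br)Br
Why: Appel bromination under neutral conditions converts the C7 alcohol into the primary bromide without disturbing the enol triflate.

**Step 16**
Reactants: 23
Product: 25 tert-butyl({(3R)-3-methyl-5-[(1R,2R,4aS)-1,2,5,5-tetramethyl-1,2,3,4,4a,5,6,7-octahydronaphthalen-1-yl]pentyl}oxy)diphenylsilane, via alkylnickel triflate 24 (not isolated)
Conditions: NiBr2(MeOCH2CH2OMe) (15 mol %), C2-symmetric 4,4'-diisopropyl-4,4',5,5'-tetrahydro-2,2'-bioxazole (18 mol %, using the enantiomer that gives 25), Mn powder (3 equiv), NaI (0.5 equiv), DMA, 0.01 M, 30 °C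
Reagents that add atoms: none
Why: Proposed new method: oxidative addition of zerovalent nickel into the vinylic C10–OTf bond gives an alkenylnickel held cis to the C2–C4 tether by the (Z)-triflate geometry, which inserts the pendant C5=C6 vinyl group 6-exo-trig (C10–C5, ring A, the C1=C10 alkene staying endocyclic); the primary alkylnickel at C6 (24) is then reduced by Mn, abstracts bromine from C7 and recombines to a seven-membered trivalent nickelacycle whose C(sp3)–C(sp3) reductive elimination closes ring B (C6–C7). The closest known reaction type is the nickel-catalysed reductive aryl- or alkenyl-alkylation of a tethered alkene with two electrophiles (cyclisation/cross-coupling), here made fully intramolecular. C5 is the only new stereocentre and is set in the migratory insertion; because the C9 centre presents a methyl and a CH2 arm of similar size, the substrate bias is weak and the face is assigned to the chiral bioxazoline ligand, while C8 and C9 are carried in and place the C8 methyl equatorial on the ring B chair. The step needs insertion to outrun β-hydride elimination at C5–H and direct coupling of the two termini: direct coupling would require a cyclobutene, the gem-dimethyl group at C4 favours the 6-exo mode over 7-endo, and the β-branched primary bromide resists substitution yet is a good halogen-atom donor.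

**Step 17**
Reactants: 25
Product: 26 (3R)-3-methyl-5-[(1R,2R,4aS)-1,2,5,5-tetramethyl-1,2,3,4,4a,5,6,7-octahydronaphthalen-1-yl]pentan-1-ol
Conditions: TBAF, THF, rt
Reagents that add atoms: none
Why: Fluoride-mediated desilylation releases the C15 alcohol.

**Step 18**
Reactants: 26
Product: 28 (3R)-3-methyl-5-[(1R,2R,4aS)-1,2,5,5-tetramethyl-1,2,3,4,4a,5,6,7-octahydronaphthalen-1-yl]pentanoic acid, via aldehyde 27 (not isolated)
Conditions: TEMPO (20 mol %), PhI(OAc)2, MeCN/H2O (1:1), rt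
Reagents that add atoms: water, O
Why: Oxoammonium (TEMPO) oxidation should take the primary alcohol through the aldehyde hydrate to the acid and leave the hindered trisubstituted alkene untouched.

**Step 19**
Reactants: 28; 29 2,2-dimethyl-1,3-dioxan-5-ol
Product: 30 2,2-dimethyl-1,3-dioxan-5-yl (3R)-3-methyl-5-[(1R,2R,4aS)-1,2,5,5-tetramethyl-1,2,3,4,4a,5,6,7-octahydronaphthalen-1-yl]pentanoate
Conditions: EDC·HCl, DMAP, CH2Cl2, rt
Reagents that add atoms: none
Why: Carbodiimide (Steglich) esterification acylates the secondary hydroxyl of the 1,3-protected glycerol, which fixes the acyl group on O-2.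

**Step 20**
Reactants: 30
Product: 31 1,3-dihydroxypropan-2-yl (3R)-3-methyl-5-[(1R,2R,4aS)-1,2,5,5-tetramethyl-1,2,3,4,4a,5,6,7-octahydronaphthalen-1-yl]pentanoate (CNP0174907.2)
Conditions: AcOH/H2O/THF (3:1:1), rt
Reagents that add atoms: none
Why: Mild acid hydrolysis of the six-membered acetonide should free the two primary hydroxyls under conditions chosen to be too mild for acyl migration or alkene isomerisation.

**Compound list**
1 | (R)-citronellol, (3R)-3,7-dimethyloct-6-en-1-ol | C[C@H](CCC=C(C)C)CCO | starting material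
2 | tert-butyl{[(3R)-3,7-dimethyloct-6-en-1-yl]oxy}diphenylsilane | C[C@H](CCC=C(C)C)CCO[Si](c1ccccc1)(c1ccccc1)C(C)(C)C | intermediate
3 | ozonide of 2, 3,3-dimethyl-5-{(3R)-5-[(tert-butyldiphenylsilyl)oxy]-3-methylpentyl}-1,2,4-trioxolane | C[C@H](CCC1OOC(C)(C)O1)CCO[Si](c1ccccc1)(c1ccccc1)C(C)(C)C | intermediate
4 | (4R)-6-[(tert-butyldiphenylsilyl)oxy]-4-methylhexanal | C[C@H](CCC=O)CCO[Si](c1ccccc1)(c1ccccc1)C(C)(C)C | intermediate
5 | tert-butyl{[(3R)-3-methylhept-6-yn-1-yl]oxy}diphenylsilane | C[C@H](CCC#C)CCO[Si](c1ccccc1)(c1ccccc1)C(C)(C)C | intermediate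
6 | alkenylalane, {(1E,5R)-7-[(tert-butyldiphenylsilyl)oxy]-2,5-dimethylhept-1-en-1-yl}dimethylaluminium | C[C@H](CC/C(C)=C/[Al](C)C)CCO[Si](c1ccccc1)(c1ccccc1)C(C)(C)C | intermediate
7 | (2E,6R)-8-[(tert-butyldiphenylsilyl)oxy]-3,6-dimethyloct-2-en-1-ol | C[C@H](CC/C(C)=C/CO)CCO[Si](c1ccccc1)(c1ccccc1)C(C)(C)C | intermediate
8 | propanoyl chloride | CCC(Cl)=O | starting material
9 | (2E,6R)-8-[(tert-butyldiphenylsilyl)oxy]-3,6-dimethyloct-2-en-1-yl propanoate | C[C@H](CC/C(C)=C/COC(=O)CC)CCO[Si](c1ccccc1)(c1ccccc1)C(C)(C)C | intermediate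
10 | boron ketene acetal, E(O)-enolate of 9 bound to the (4R,5R)-4,5-diphenyl-1,3-bis{[3,5-bis(trifluoromethyl)phenyl]sulfonyl}-1,3,2-diazaborolidin-2-yl group | C[C@H](CC/C(C)=C/CO\C(OB1N(S(=O)(=O)c2cc(C(F)(F)F)cc(C(F)(F)F)c2)[C@H](c2ccccc2)[C@@H](c2ccccc2)N1S(=O)(=O)c1cc(C(F)(F)F)cc(C(F)(F)F)c1)=C/C)CCO[Si](c1ccccc1)(c1ccccc1)C(C)(C)C | intermediate
11 | (2S,3S,6R)-8-[(tert-butyldiphenylsilyl)oxy]-3-ethenyl-2,3,6-trimethyloctanoic acid | C[C@H](CC[C@@]([C@H](C)C(=O)O)(C)C=C)CCO[Si](c1ccccc1)(c1ccccc1)C(C)(C)C | intermediate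
12 | (2S,3S,6R)-8-[(tert-butyldiphenylsilyl)oxy]-3-ethenyl-2,3,6-trimethyloctan-1-ol | C[C@H](CC[C@@]([C@H](C)CO)(C)C=C)CCO[Si](c1ccccc1)(c1ccccc1)C(C)(C)C | intermediate
13 | tert-butyl{[(2S,3S,6R)-8-[(tert-butyldiphenylsilyl)oxy]-3-ethenyl-2,3,6-trimethyloctyl]oxy}dimethylsilane | C[C@H](CC[C@@]([C@H](C)CO[Si](C)(C)C(C)(C)C)(C)C=C)CCO[Si](c1ccccc1)(c1ccccc1)C(C)(C)C | intermediate
14 | (3R,6R)-8-[(tert-butyldiphenylsilyl)oxy]-3-{(2S)-1-[(tert-butyldimethylsilyl)oxy]propan-2-yl}-3,6-dimethyloctan-2-one | C[C@H](CC[C@@]([C@H](C)CO[Si](C)(C)C(C)(C)C)(C)C(C)=O)CCO[Si](c1ccccc1)(c1ccccc1)C(C)(C)C | intermediate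
15 | methyl 3,3-dimethylpent-4-enoate | COC(=O)CC(C)(C)C=C | starting material
16 | 3,3-dimethylpent-4-en-1-ol | OCCC(C)(C)C=C | intermediate
17 | 5-iodo-3,3-dimethylpent-1-ene | ICCC(C)(C)C=C | intermediate
18 | lithium enolate of 14 | C[C@H](CC[C@@]([C@H](C)CO[Si](C)(C)C(C)(C)C)(C)C(=C)O[Li])CCO[Si](c1ccccc1)(c1ccccc1)C(C)(C)C | intermediate
19 | (3R,6R)-1-[(tert-butyldiphenylsilyl)oxy]-6-{(2S)-1-[(tert-butyldimethylsilyl)oxy]propan-2-yl}-3,6,11,11-tetramethyltridec-12-en-7-one | C[C@H](CC[C@@]([C@H](C)CO[Si](C)(C)C(C)(C)C)(C)C(=O)CCCC(C)(C)C=C)CCO[Si](c1ccccc1)(c1ccccc1)C(C)(C)C | intermediate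
20 | potassium (Z)-enolate of 19 | C[C@H](CC[C@@]([C@H](C)CO[Si](C)(C)C(C)(C)C)(C)/C(O[K])=C/CCC(C)(C)C=C)CCO[Si](c1ccccc1)(c1ccccc1)C(C)(C)C | intermediate
21 | (3R,6R,7Z)-1-[(tert-butyldiphenylsilyl)oxy]-6-{(2S)-1-[(tert-butyldimethylsilyl)oxy]propan-2-yl}-3,6,11,11-tetramethyltrideca-7,12-dien-7-yl trifluoromethanesulfonate | C[C@H](CC[C@@]([C@H](C)CO[Si](C)(C)C(C)(C)C)(C)/C(OS(=O)(=O)C(F)(F)F)=C/CCC(C)(C)C=C)CCO[Si](c1ccccc1)(c1ccccc1)C(C)(C)C | intermediate
22 | (3R,6R,7Z)-1-[(tert-butyldiphenylsilyl)oxy]-6-[(2S)-1-hydroxypropan-2-yl]-3,6,11,11-tetramethyltrideca-7,12-dien-7-yl trifluoromethanesulfonate | C[C@H](CC[C@@]([C@H](C)CO)(C)/C(OS(=O)(=O)C(F)(F)F)=C/CCC(C)(C)C=C)CCO[Si](c1ccccc1)(c1ccccc1)C(C)(C)C | intermediate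
23 | (3R,6R,7Z)-6-[(2S)-1-bromopropan-2-yl]-1-[(tert-butyldiphenylsilyl)oxy]-3,6,11,11-tetramethyltrideca-7,12-dien-7-yl trifluoromethanesulfonate | C[C@H](CC[C@@]([C@H](C)CBr)(C)/C(OS(=O)(=O)C(F)(F)F)=C/CCC(C)(C)C=C)CCO[Si](c1ccccc1)(c1ccccc1)C(C)(C)C | intermediate
24 | alkylnickel triflate after ring A closure (bioxazoline ligand not drawn) | C[C@H](CC[C@@]([C@H](C)CBr)(C)C1=CCCC(C)(C)[C@@H]1C[Ni]OS(=O)(=O)C(F)(F)F)CCO[Si](c1ccccc1)(c1ccccc1)C(C)(C)C | intermediate
25 | tert-butyl({(3R)-3-methyl-5-[(1R,2R,4aS)-1,2,5,5-tetramethyl-1,2,3,4,4a,5,6,7-octahydronaphthalen-1-yl]pentyl}oxy)diphenylsilane | C[C@H](CC[C@@]1(C)C2=CCCC(C)(C)[C@@H]2CC[C@H]1C)CCO[Si](c1ccccc1)(c1ccccc1)C(C)(C)C | intermediate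
26 | (3R)-3-methyl-5-[(1R,2R,4aS)-1,2,5,5-tetramethyl-1,2,3,4,4a,5,6,7-octahydronaphthalen-1-yl]pentan-1-ol | C[C@H](CC[C@@]1(C)C2=CCCC(C)(C)[C@@H]2CC[C@H]1C)CCO | intermediate
27 | (3R)-3-methyl-5-[(1R,2R,4aS)-1,2,5,5-tetramethyl-1,2,3,4,4a,5,6,7-octahydronaphthalen-1-yl]pentanal | C[C@H](CC[C@@]1(C)C2=CCCC(C)(C)[C@@H]2CC[C@H]1C)CC=O | intermediate
28 | (3R)-3-methyl-5-[(1R,2R,4aS)-1,2,5,5-tetramethyl-1,2,3,4,4a,5,6,7-octahydronaphthalen-1-yl]pentanoic acid | C[C@H](CC[C@@]1(C)C2=CCCC(C)(C)[C@@H]2CC[C@H]1C)CC(=O)O | intermediate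
29 | 2,2-dimethyl-1,3-dioxan-5-ol | CC1(C)OCC(O)CO1 | starting material
30 | 2,2-dimethyl-1,3-dioxan-5-yl (3R)-3-methyl-5-[(1R,2R,4aS)-1,2,5,5-tetramethyl-1,2,3,4,4a,5,6,7-octahydronaphthalen-1-yl]pentanoate | C[C@H](CC[C@@]1(C)C2=CCCC(C)(C)[C@@H]2CC[C@H]1C)CC(=O)OC1COC(C)(C)OC1 | intermediate
31 | 1,3-dihydroxypropan-2-yl (3R)-3-methyl-5-[(1R,2R,4aS)-1,2,5,5-tetramethyl-1,2,3,4,4a,5,6,7-octahydronaphthalen-1-yl]pentanoate | C[C@H](CC[C@@]1(C)C2=CCCC(C)(C)[C@@H]2CC[C@H]1C)CC(=O)OC(CO)CO | target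

**Totals**
Total step count: 20. Longest linear sequence: 18 (steps 1–9 and 12–20; steps 10–11 make the side fragment 17).

**Steps most likely to fail**

1. Step 16 (proposed new method). β-Hydride elimination of the C6 alkylnickel, or simple reduction of either electrophile, may outrun ring B closure, and face selection at C5 in the insertion may be insufficient. The fallback replaces organonickel catalysis by a tin-hydride radical chain; it sets out from 19 and comes back at 25. Ketone 19 should be converted with hydrazine hydrate (Et3N, EtOH, reflux) into the hydrazone of 19 F1, and iodine/tetramethylguanidine in Et2O should then give the vinyl iodide F2 (E/Z mixture, which is irrelevant for a vinyl radical). HF·pyridine should free the C7 alcohol F3, and Dess–Martin periodinane buffered with NaHCO3 should give the C7 aldehyde F4. Slow addition of Bu3SnH with AIBN in benzene at 80 °C should generate the C10 vinyl radical, which closes ring A 6-exo onto C5=C6; the C6 radical then adds 6-exo to the aldehyde carbon to give the 7-hydroxy derivative of 25 F5 (C7 epimers; any C5 epimer would be separated here). NaH/CS2/MeI should give the S-methyl xanthate F6, and Barton–McCombie deoxygenation (Bu3SnH, AIBN, toluene, 110 °C) should give 25.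

2. Step 6. The [3,3] shift through a congested chair that forms the quaternary C9 may be slow, with erosion of enolate geometry or of enantioface selection, or with the opposite sense. The fallback replaces reagent control by chirality transfer from a carbinol centre; it sets out from 5 and comes back at 14. Carboalumination of 5 as in step 4, with the alkenylalane 6 trapped by acetyl chloride, should give the enone (3E,7R)-9-[(tert-butyldiphenylsilyl)oxy]-4,7-dimethylnon-3-en-2-one F7. Corey–Bakshi–Shibata reduction ((S)-Me-oxazaborolidine, BH3·SMe2, THF, −20 °C) should give the (2R)-allylic alcohol F8, and propanoyl chloride/pyridine its propanoate F9. A classical Ireland–Claisen rearrangement (LiN(iPr)2, Me3SiCl, THF, −78 °C to rt) through the chair with the carbinol methyl equatorial should give (2S,3S,6R)-8-[(tert-butyldiphenylsilyl)oxy]-2,3,6-trimethyl-3-[(1E)-prop-1-en-1-yl]octanoic acid F10. LiAlH4 should give the alcohol F11 and TBSCl/imidazole the silyl ether F12. Ozonolysis (O3, then Me2S) should give the C10 aldehyde F13, MeMgBr (THF, −78 °C) the secondary alcohol F14, and Dess–Martin oxidation the methyl ketone 14.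

3. Step 20. The acyl group may migrate from O-2 to O-1 of glycerol during the acidic acetal cleavage. The fallback replaces the acid-labile acetal by fluoride-labile silyl ethers; it sets out from 28 and comes back at 31. Acid 28 should be esterified (EDC·HCl, DMAP, CH2Cl2) with 1,3-bis[(triisopropylsilyl)oxy]propan-2-ol F15 (from glycerol, iPr3SiCl and imidazole) to give the bis-silyl ester F16, and Et3N·3HF in THF/MeCN at 0 °C should then release 31.

**Further compounds**
F1 | step 16 | hydrazone of 19 | C[C@H](CC[C@@]([C@H](C)CO[Si](C)(C)C(C)(C)C)(C)C(=NN)CCCC(C)(C)C=C)CCO[Si](c1ccccc1)(c1ccccc1)C(C)(C)C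
F2 | step 16 | vinyl iodide, 7-iodo analogue of 21 (E/Z mixture) | C[C@H](CC[C@@]([C@H](C)CO[Si](C)(C)C(C)(C)C)(C)C(I)=CCCC(C)(C)C=C)CCO[Si](c1ccccc1)(c1ccccc1)C(C)(C)C
F3 | step 16 | C7 alcohol of F2 | C[C@H](CC[C@@]([C@H](C)CO)(C)C(I)=CCCC(C)(C)C=C)CCO[Si](c1ccccc1)(c1ccccc1)C(C)(C)C
F4 | step 16 | C7 aldehyde of F3 | C[C@H](CC[C@@]([C@H](C)C=O)(C)C(I)=CCCC(C)(C)C=C)CCO[Si](c1ccccc1)(c1ccccc1)C(C)(C)C
F5 | step 16 | 7-hydroxy derivative of 25 (C7 epimers) | C[C@H](CC[C@@]1(C)C2=CCCC(C)(C)[C@@H]2CC(O)[C@H]1C)CCO[Si](c1ccccc1)(c1ccccc1)C(C)(C)C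
F6 | step 16 | S-methyl xanthate of F5 | C[C@H](CC[C@@]1(C)C2=CCCC(C)(C)[C@@H]2CC(OC(=S)SC)[C@H]1C)CCO[Si](c1ccccc1)(c1ccccc1)C(C)(C)C
F7 | step 6 | (3E,7R)-9-[(tert-butyldiphenylsilyl)oxy]-4,7-dimethylnon-3-en-2-one | C[C@H](CC/C(C)=C/C(C)=O)CCO[Si](c1ccccc1)(c1ccccc1)C(C)(C)C
F8 | step 6 | (2R,3E,7R)-9-[(tert-butyldiphenylsilyl)oxy]-4,7-dimethylnon-3-en-2-ol | C[C@H](CC/C(C)=C/[C@@H](C)O)CCO[Si](c1ccccc1)(c1ccccc1)C(C)(C)C
F9 | step 6 | (2R,3E,7R)-9-[(tert-butyldiphenylsilyl)oxy]-4,7-dimethylnon-3-en-2-yl propanoate | C[C@H](CC/C(C)=C/[C@@H](C)OC(=O)CC)CCO[Si](c1ccccc1)(c1ccccc1)C(C)(C)C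
F10 | step 6 | (2S,3S,6R)-8-[(tert-butyldiphenylsilyl)oxy]-2,3,6-trimethyl-3-[(1E)-prop-1-en-1-yl]octanoic acid | C[C@H](CC[C@@]([C@H](C)C(=O)O)(C)/C=C/C)CCO[Si](c1ccccc1)(c1ccccc1)C(C)(C)C
F11 | step 6 | (2S,3S,6R)-8-[(tert-butyldiphenylsilyl)oxy]-2,3,6-trimethyl-3-[(1E)-prop-1-en-1-yl]octan-1-ol | C[C@H](CC[C@@]([C@H](C)CO)(C)/C=C/C)CCO[Si](c1ccccc1)(c1ccccc1)C(C)(C)C
F12 | step 6 | tert-butyldimethylsilyl ether of F11 | C[C@H](CC[C@@]([C@H](C)CO[Si](C)(C)C(C)(C)C)(C)/C=C/C)CCO[Si](c1ccccc1)(c1ccccc1)C(C)(C)C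
F13 | step 6 | (2R,5R)-7-[(tert-butyldiphenylsilyl)oxy]-2-{(2S)-1-[(tert-butyldimethylsilyl)oxy]propan-2-yl}-2,5-dimethylheptanal | C[C@H](CC[C@@]([C@H](C)CO[Si](C)(C)C(C)(C)C)(C)C=O)CCO[Si](c1ccccc1)(c1ccccc1)C(C)(C)C
F14 | step 6 | (3R,6R)-8-[(tert-butyldiphenylsilyl)oxy]-3-{(2S)-1-[(tert-butyldimethylsilyl)oxy]propan-2-yl}-3,6-dimethyloctan-2-ol (C2 epimers) | C[C@H](CC[C@@]([C@H](C)CO[Si](C)(C)C(C)(C)C)(C)C(C)O)CCO[Si](c1ccccc1)(c1ccccc1)C(C)(C)C
F15 | step 20 | 1,3-bis[(triisopropylsilyl)oxy]propan-2-ol | CC(C)[Si](OCC(O)CO[Si](C(C)C)(C(C)C)C(C)C)(C(C)C)C(C)C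
F16 | step 20 | 1,3-bis[(triisopropylsilyl)oxy]propan-2-yl ester of 28 | C[C@H](CC[C@@]1(C)C2=CCCC(C)(C)[C@@H]2CC[C@H]1C)CC(=O)OC(CO[Si](C(C)C)(C(C)C)C(C)C)CO[Si](C(C)C)(C(C)C)C(C)C
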